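**Plan**

Drimane numbering is used. Ring A holds the 1,4-dione C3(=O)–C4(CH3)2–C5H–C6(=O): the gem-dimethyl carbon C4 lies between ketone C3 and C5, and C5 is alpha to the ring-B enone carbonyl C6.
First cut: the C3–C4 bond, with C3 re-joined to C5. This contracts ring A to a cyclopentanone (C1, C2, C3, C5, C10) that carries C4 as an isopropenyl group on C5.
Further cuts: C3–C5 (Dieckmann), C6=O (allylic oxidation), C11–OAr (Mitsunobu), C9–C11 (sulfonium ylide), C10–C1 and C10–CH3 (enolate alkylations). What remains is (S)-carvone; its ring is ring B and its isopropenyl carbon is C4.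
Forward: ring B is present from the start, the cyclopentanone is closed onto it, and ring A arises last by one-carbon ring expansion (radical 1,2-acyl shift started by hydrogen-atom transfer to the isopropenyl group).
Stereochemistry: the carvone stereocentre (C5) steers the allylation at C10 (anti) and, through the ring conformation, the ylide attack at C9; Pd/formate hydrogenolysis then inverts C9.
C5 itself is erased in the key step and re-formed trans (H anti to the axial C10 methyl, which is also the thermodynamic ring fusion).

Key step: step 10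

Remark: compound 3 is carried as a mixture of epimers at its new methyl-bearing carbon, because that carbon is planarised again in step 2.

**Route**

Step 1
Reactants: 1 (S)-(+)-carvone; 2 iodomethane
Product: 3 (5S,6R)-2,6-dimethyl-5-(prop-1-en-2-yl)cyclohex-2-en-1-one (trans-6-methylcarvone, with its 6-epimer)
Conditions: LDA, THF, −78 °C; MeI, −78 → −20 °C
Reagents that add atoms: iodomethane, CI
Why: kinetic alpha'-deprotonation gives the cross-conjugated lithium enolate, which is methylated at C6 (enolate alkylation); the configuration formed here does not matter because the centre is enolised again in step 2.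

Step 2
Reactants: 3 trans-6-methylcarvone; 4 allyl bromide
Product: 5 (5R,6R)-2,6-dimethyl-6-(prop-2-en-1-yl)-5-(prop-1-en-2-yl)cyclohex-2-en-1-one (allyl trans, methyl cis to the isopropenyl group)
Conditions: LDA, THF, −78 → 0 °C; allyl bromide, DMPU, −78 °C → rt
Reagents that add atoms: allyl bromide, C=CCBr
Why: a second kinetic alpha'-enolate alkylation should create the quaternary carbon (future C10) with the allyl group entering anti to the vicinal isopropenyl group, the usual course of 6,6-dialkylation of carvone.

Step 3
Reactants: 5 6-allyl-6-methylcarvone; 6 trimethylsulfonium iodide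
Product: 7 (3R,7R,8R)-4,8-dimethyl-7-(prop-1-en-2-yl)-8-(prop-2-en-1-yl)-1-oxaspiro[2.5]oct-4-ene (oxirane oxygen syn to the C-methyl and the isopropenyl group)
Conditions: Me3S+ I−, n-BuLi, THF, −10 °C → rt
Reagents that add atoms: trimethylsulfonium iodide, C[S+](C)C.[I-]
Why: Corey–Chaykovsky epoxidation, in which the small sulfonium methylide adds 1,2 to the enone carbonyl from the face anti to the pseudoaxial C-methyl and the isopropenyl group (Felkin-type axial attack), so the new CH2 sits on that face and the oxygen on the other.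

Step 4
Reactants: 7 alkenyl oxirane
Product: 8 [(1R,5R,6R)-2,6-dimethyl-5-(prop-1-en-2-yl)-6-(prop-2-en-1-yl)cyclohex-2-en-1-yl]methanol
Conditions: Pd2(dba)3·CHCl3 (cat.), n-Bu3P, HCO2H, Et3N, dioxane, rt
Reagents that add atoms: none
Why: Pd(0) ionises the alkenyl oxirane with inversion to a pi-allyl complex and the palladium formate delivers hydride from the metal face to the more substituted allyl terminus (Pd-catalysed formate hydrogenolysis of alkenyl oxiranes), which should give C9–H anti and CH2OH syn to the C-methyl together with the C7=C8 alkene.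

Step 5
Reactants: 8 homoallylic alcohol; 9 7-hydroxycoumarin (umbelliferone)
Product: 10 7-{[(1R,5R,6R)-2,6-dimethyl-5-(prop-1-en-2-yl)-6-(prop-2-en-1-yl)cyclohex-2-en-1-yl]methoxy}-2H-chromen-2-one
Conditions: PPh3, DIAD, THF, 0 → 45 °C
Reagents that add atoms: 7-hydroxycoumarin, Oc1ccc2ccc(=O)oc2c1
Why: Mitsunobu etherification of the primary alcohol with the acidic phenol, done before any carbonyl is present that could trigger loss of the aryloxide; no stereocentre is touched.

Step 6
Reactants: 10 aryl ether
Product: 11 3-[(1R,2R,6R)-1,3-dimethyl-2-{[(2-oxo-2H-chromen-7-yl)oxy]methyl}-6-(prop-1-en-2-yl)cyclohex-3-en-1-yl]propanal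
Conditions: PdCl2(PhCN)2 (cat.), CuCl2·2H2O (cat.), AgNO2 (cat.), O2 (1 atm), t-BuOH/MeNO2, rt
Reagents that add atoms: dioxygen, O=O
Why: the nitrite-modified, aldehyde-selective (anti-Markovnikov) Wacker oxidation acts only on the monosubstituted terminal alkene, and the neighbouring quaternary carbon further disfavours the methyl-ketone mode; the 1,1-di- and trisubstituted alkenes and the coumarin are inert.

Step 7
Reactants: 11 aldehyde
Product: 13 methyl 3-[(1R,2R,6R)-1,3-dimethyl-2-{[(2-oxo-2H-chromen-7-yl)oxy]methyl}-6-(prop-1-en-2-yl)cyclohex-3-en-1-yl]propanoate, via carboxylic acid 12 (not isolated)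
Conditions: NaClO2, NaH2PO4, 2-methyl-2-butene, t-BuOH/H2O, 0 °C → rt; then TMSCHN2, PhMe/MeOH, 0 °C
Reagents that add atoms: sodium chlorite, [Na+].[O-]Cl=O; (trimethylsilyl)diazomethane, C[Si](C)(C)C=[N+]=[N-]
Why: Pinnick oxidation with a hypochlorite scavenger spares the alkenes, and methylation of the acid gives the ester needed as the acyl donor in step 9.

Step 8
Reactants: 13 methyl ester
Product: 14 methyl 3-[(1S,2R,6R)-1,3-dimethyl-5-oxo-2-{[(2-oxo-2H-chromen-7-yl)oxy]methyl}-6-(prop-1-en-2-yl)cyclohex-3-en-1-yl]propanoate
Conditions: CrO3, 3,5-dimethylpyrazole, CH2Cl2, −20 °C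
Reagents that add atoms: chromium trioxide, O=[Cr](=O)=O
Why: allylic oxidation of the trisubstituted cyclohexene at its only allylic ring CH2 (C6) should give the enone while the less electron-rich isopropenyl group is spared; any drift of the isopropenyl group into conjugation would be harmless, since both isomers give the same dienolate in step 9.

Step 9
Reactants: 14 enone ester
Product: 15 7-{[(3aS,4R,7aR)-3a,5-dimethyl-1,7-dioxo-7a-(prop-1-en-2-yl)-2,3,3a,4,7,7a-hexahydro-1H-inden-4-yl]methoxy}-2H-chromen-2-one (cis-fused)
Conditions: LiHMDS (2.2 equiv), THF, −78 → −20 °C; AcOH, −78 °C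
Reagents that add atoms: none
Why: Dieckmann-type intramolecular acylation, in which kinetic deprotonation at the doubly activated C5–H gives a dienolate that attacks the ester through its alpha carbon (5-exo-trig; gamma attack would need a seven-membered ring), closing the cyclopentanone and making C5 quaternary, while the second equivalent of base stores the product as its C2 enolate and so protects the non-enolisable 1,3-diketone from retro-Claisen opening; the C5 configuration is set by the tether and is erased in step 10.

Step 10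
Reactants: 15 bicyclic 2-isopropenyl-1,3-diketone
Product: 18 epi-conferdione, via tertiary alkyl radical 16 (not isolated), via ring-expanded alpha-keto radical 17 (not isolated)
Conditions: Fe(acac)3 (30 mol%), PhSiH3, EtOH/THF, 60 °C, Ar, 0.01 M
Reagents that add atoms: none
Why: An iron hydride formed from Fe(acac)3 and PhSiH3 transfers a hydrogen atom to the CH2 terminus of the isopropenyl group to give the tertiary radical 16 at C4; this adds 3-exo-trig to the adjacent cyclopentanone carbonyl C3, and the cyclopropyloxy radical opens by beta-scission of the C3–C5 bond, so that C4 is inserted between C3 and C5 and ring A grows from five to six atoms, leaving radical 17 at C5 stabilised by the enone carbonyl C6. The closest known reaction type is the hydrogen-atom-transfer-initiated Dowd–Beckwith ring expansion of alpha-alkenyl beta-dicarbonyl compounds. The only ring that is closed is the transient cyclopropane (3-exo-trig); ring A itself arises by the 1,2-acyl shift. Radical 17 is reduced by Fe(II) to the enolate and protonated by ethanol (or quenched by H-atom transfer) on the face anti to the axial C10 methyl, which should give the trans ring fusion; this centre is alpha to C6=O, so the trans configuration is also the one reached on equilibration, and because the C5 configuration of 15 is lost in the radical either C5 epimer of 15 would converge on 18. The step needs attack on C3=O and not on the enone carbonyl C6=O, and rearrangement faster than simple reduction of 16: attack on the unconjugated cyclopentanone costs no enone conjugation, the acyl shift is reversible and the decalin radical 17 is the thermodynamic sink, and high dilution with a slow hydrogen donor disfavours premature reduction.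

**Compound list**

1 | (S)-(+)-carvone, (5S)-2-methyl-5-(prop-1-en-2-yl)cyclohex-2-en-1-one | CC1=CC[C@H](C(C)=C)CC1=O | starting material
2 | iodomethane | CI | starting material
3 | (5S,6R)-2,6-dimethyl-5-(prop-1-en-2-yl)cyclohex-2-en-1-one (major epimer drawn) | CC1=CC[C@H](C(C)=C)[C@@H](C)C1=O | intermediate
4 | allyl bromide | C=CCBr | starting material
5 | (5R,6R)-2,6-dimethyl-6-(prop-2-en-1-yl)-5-(prop-1-en-2-yl)cyclohex-2-en-1-one | CC1=CC[C@H](C(C)=C)[C@@](C)(CC=C)C1=O | intermediate
6 | trimethylsulfonium iodide | C[S+](C)C.[I-] | starting material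
7 | (3R,7R,8R)-4,8-dimethyl-7-(prop-1-en-2-yl)-8-(prop-2-en-1-yl)-1-oxaspiro[2.5]oct-4-ene | CC1=CC[C@H](C(C)=C)[C@@](C)(CC=C)[C@@]12CO2 | intermediate
8 | [(1R,5R,6R)-2,6-dimethyl-5-(prop-1-en-2-yl)-6-(prop-2-en-1-yl)cyclohex-2-en-1-yl]methanol | CC1=CC[C@H](C(C)=C)[C@@](C)(CC=C)[C@@H]1CO | intermediate
9 | 7-hydroxycoumarin (umbelliferone) | Oc1ccc2ccc(=O)oc2c1 | starting material
10 | 7-{[(1R,5R,6R)-2,6-dimethyl-5-(prop-1-en-2-yl)-6-(prop-2-en-1-yl)cyclohex-2-en-1-yl]methoxy}-2H-chromen-2-one | CC1=CC[C@H](C(C)=C)[C@@](C)(CC=C)[C@@H]1COc1ccc2ccc(=O)oc2c1 | intermediate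
11 | 3-[(1R,2R,6R)-1,3-dimethyl-2-{[(2-oxo-2H-chromen-7-yl)oxy]methyl}-6-(prop-1-en-2-yl)cyclohex-3-en-1-yl]propanal | CC1=CC[C@H](C(C)=C)[C@@](C)(CCC=O)[C@@H]1COc1ccc2ccc(=O)oc2c1 | intermediate
12 | 3-[(1R,2R,6R)-1,3-dimethyl-2-{[(2-oxo-2H-chromen-7-yl)oxy]methyl}-6-(prop-1-en-2-yl)cyclohex-3-en-1-yl]propanoic acid | CC1=CC[C@H](C(C)=C)[C@@](C)(CCC(=O)O)[C@@H]1COc1ccc2ccc(=O)oc2c1 | intermediate
13 | methyl 3-[(1R,2R,6R)-1,3-dimethyl-2-{[(2-oxo-2H-chromen-7-yl)oxy]methyl}-6-(prop-1-en-2-yl)cyclohex-3-en-1-yl]propanoate | CC1=CC[C@H](C(C)=C)[C@@](C)(CCC(=O)OC)[C@@H]1COc1ccc2ccc(=O)oc2c1 | intermediate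
14 | methyl 3-[(1S,2R,6R)-1,3-dimethyl-5-oxo-2-{[(2-oxo-2H-chromen-7-yl)oxy]methyl}-6-(prop-1-en-2-yl)cyclohex-3-en-1-yl]propanoate | CC1=CC(=O)[C@H](C(C)=C)[C@@](C)(CCC(=O)OC)[C@@H]1COc1ccc2ccc(=O)oc2c1 | intermediate
15 | 7-{[(3aS,4R,7aR)-3a,5-dimethyl-1,7-dioxo-7a-(prop-1-en-2-yl)-2,3,3a,4,7,7a-hexahydro-1H-inden-4-yl]methoxy}-2H-chromen-2-one | CC1=CC(=O)[C@@]2(C(C)=C)C(=O)CC[C@@]2(C)[C@@H]1COc1ccc2ccc(=O)oc2c1 | intermediate
16 | tertiary alkyl radical (15 with H added to the isopropenyl CH2; radical at C4) | CC1=CC(=O)[C@@]2([C](C)C)C(=O)CC[C@@]2(C)[C@@H]1COc1ccc2ccc(=O)oc2c1 | intermediate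
17 | ring-expanded alpha-keto radical (decalin-dione skeleton; radical at C5) | CC1=CC(=O)[C]2C(C)(C)C(=O)CC[C@@]2(C)[C@@H]1COc1ccc2ccc(=O)oc2c1 | intermediate
18 | epi-conferdione, 7-{[(1R,4aS,8aS)-2,5,5,8a-tetramethyl-4,6-dioxo-1,4,4a,5,6,7,8,8a-octahydronaphthalen-1-yl]methoxy}-2H-chromen-2-one | CC1=CC(=O)[C@@H]2C(C)(C)C(=O)CC[C@@]2(C)[C@@H]1COc1ccc2ccc(=O)oc2c1 | target

**Step count and risks**

Total steps: 10. Longest linear sequence: 10 steps, from (S)-carvone.

Step 10 is the most exposed. The tertiary radical may attack the enone carbonyl instead of the cyclopentanone carbonyl (ring B would expand), it may be reduced before it rearranges, or it may be intercepted by the coumarin double bond. The fallback builds ring A directly by an acyl-radical cyclisation and sets out from aldehyde 11. The aldehyde is protected with HC(OMe)3 and PPTS in MeOH as the dimethyl acetal F1. Allylic oxidation with CrO3 and 3,5-dimethylpyrazole then gives the enone acetal F2. DBU moves the isopropenyl double bond into conjugation to give the isopropylidene enone acetal F3. PPTS in wet acetone releases the isopropylidene keto-aldehyde F4. Heating F4 with tert-dodecanethiol and 1,1'-azobis(cyclohexanecarbonitrile) in chlorobenzene should generate the acyl radical at C3, which adds to the beta carbon C4 of the isopropylidene enone; the C5 radical takes hydrogen from the thiol anti to the C10 methyl. The fallback comes back to the route at compound 18.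

Step 9 may suffer from reopening of the congested, non-enolisable 1,3-diketone by methoxide, slow bond formation at the hindered C5, or base-induced loss of the aryloxide through the extended enolate. The fallback replaces strong-base Dieckmann closure by soft-enolisation acylation with an activated ester and sets out from acid 12, isolated after the Pinnick stage of step 7. Allylic oxidation with CrO3 and 3,5-dimethylpyrazole gives the enone acid F5. EDC and pentafluorophenol convert it into the pentafluorophenyl ester F6. MgBr2·OEt2 and i-Pr2NEt in CH2Cl2 at room temperature should then enolise the ketone at C5 and acylate it intramolecularly, releasing only the non-nucleophilic pentafluorophenoxide. The fallback comes back to the route at compound 15.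

Step 4 may fail through hydride delivery to the wrong allyl terminus, beta-hydride elimination of the pi-allyl complex to a diene, or Pd–H isomerisation of the allyl group. The fallback replaces the palladium hydride by a Lewis-acid hydride shift and sets out from oxirane 7. Methylaluminium bis(4-bromo-2,6-di-tert-butylphenoxide) in CH2Cl2 at −78 °C should open the oxirane at the tertiary allylic carbon with a 1,2-hydride shift anti to the departing oxygen (Meinwald rearrangement), giving the beta,gamma-unsaturated aldehyde F7 with the same C9 configuration. Immediate reduction with NaBH4 in MeOH at −20 °C, before the aldehyde can epimerise or conjugate, comes back to the route at compound 8.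

**Further compounds**

F1 | step 10 | dimethyl acetal of aldehyde 11, 7-{[(1R,5R,6R)-6-(3,3-dimethoxypropyl)-2,6-dimethyl-5-(prop-1-en-2-yl)cyclohex-2-en-1-yl]methoxy}-2H-chromen-2-one | CC1=CC[C@H](C(C)=C)[C@@](C)(CCC(OC)OC)[C@@H]1COc1ccc2ccc(=O)oc2c1
F2 | step 10 | enone acetal, 7-{[(1R,5R,6S)-6-(3,3-dimethoxypropyl)-2,6-dimethyl-4-oxo-5-(prop-1-en-2-yl)cyclohex-2-en-1-yl]methoxy}-2H-chromen-2-one | CC1=CC(=O)[C@H](C(C)=C)[C@@](C)(CCC(OC)OC)[C@@H]1COc1ccc2ccc(=O)oc2c1
F3 | step 10 | isopropylidene enone acetal (conjugated double-bond isomer of F2, 5-(propan-2-ylidene)) | CC1=CC(=O)C(=C(C)C)[C@@](C)(CCC(OC)OC)[C@@H]1COc1ccc2ccc(=O)oc2c1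
F4 | step 10 | isopropylidene keto-aldehyde (F3 with the acetal hydrolysed to the propanal) | CC1=CC(=O)C(=C(C)C)[C@@](C)(CCC=O)[C@@H]1COc1ccc2ccc(=O)oc2c1
F5 | step 9 | enone acid, 3-[(1S,2R,6R)-1,3-dimethyl-5-oxo-2-{[(2-oxo-2H-chromen-7-yl)oxy]methyl}-6-(prop-1-en-2-yl)cyclohex-3-en-1-yl]propanoic acid | CC1=CC(=O)[C@H](C(C)=C)[C@@](C)(CCC(=O)O)[C@@H]1COc1ccc2ccc(=O)oc2c1
F6 | step 9 | pentafluorophenyl ester of F5 | CC1=CC(=O)[C@H](C(C)=C)[C@@](C)(CCC(=O)Oc2c(F)c(F)c(F)c(F)c2F)[C@@H]1COc1ccc2ccc(=O)oc2c1
F7 | step 4 | (1R,5R,6R)-2,6-dimethyl-5-(prop-1-en-2-yl)-6-(prop-2-en-1-yl)cyclohex-2-ene-1-carbaldehyde | CC1=CC[C@H](C(C)=C)[C@@](C)(CC=C)[C@@H]1C=O
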